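**The vessel.** A closed, stirred, isothermal flask holds substrate and catalyst, and the flasks differ in their catalyst charge.

common to all: substrate 0.050 M; time 2.5 d
- violet: catalyst 0.12 mM
- teal: catalyst 0.25 mM
- amber: catalyst 0.50 mM
- ochre: catalyst 1.0 mM

    isomer of the product A + catalyst ⇌ isomer of the product B + catalyst, rate k1*[catalyst]*[isomer of the product A] forward; the back reaction follows from the equilibrium constant (K1 = 1.64, k1 = 52.0 M⁻¹ h⁻¹)
    catalyst + target → catalyst + over-reaction product (k2 = 66.7 M⁻¹ h⁻¹)
    substrate + catalyst ⇌ target + catalyst, rate k3*[substrate]*[catalyst] forward; the back reaction follows from the equilibrium constant (K3 = 1.5, k3 = 21.5 M⁻¹ h⁻¹)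
    isomer of the product B + catalyst ⇌ substrate + catalyst, rate k4*[catalyst]*[isomer of the product B] forward; the back reaction follows from the equilibrium constant (k4 = 31.1 M⁻¹ h⁻¹)
    target + catalyst ⇌ isomer of the product A + catalyst, rate k5*[catalyst]*[target] forward; the back reaction follows from the equilibrium constant (K5 = 0.44, k5 = 85.3 M⁻¹ h⁻¹)

- "hardly changes" means that all values lie within two and a half points (for a concentration: within two and a half percent of the largest)
- run time (violet): 2.5 d

* [target] at the end for violet, teal, amber, ochre, in this order
* the course of these numbers from the first flask to the last (rises, then falls / hardly changes / falls all the way / rises all the way / falls, then rises)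

**One clock.** Each step carries c(catalyst) as a factor and gives the catalyst back, so catalyst charge times time is the clock of each flask.

**Crest charge.** The substrate-to-target step makes target and the over-reaction step removes it for good. In violet the over-reaction half-life of target is 3.6 d, against 11 d for the forward half-life of substrate. Taken as a two-step chain, c(target) crests when charge times time equals the logarithm of the ratio of these two rate constants, divided by their difference. Over the run of 2.5 d that gives 0.417 mM, the crest charge. In violet, target also turns forward into isomer of the product A with a half-life of 2.8 d, shorter than its over-reaction half-life. That step runs both ways, though, and this reckoning sets the isomers aside, so the crest charge is rough and gives no height.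

**Amber against ochre.** Amber and ochre look nearly the same, except that ochre has twice the catalyst. In powers of ten, amber stands 0.0784 above the crest charge and ochre 0.379 above it, while teal stands 0.223 below and violet 0.541 below. Ochre's charge lies farther from the crest than amber's, so the reckoning puts amber on top of the pair. On a hump roughly even in the logarithm, amber ends highest, followed by teal, ochre and violet. The reckoning stops at that order.

**The forecast.** The forecast gives 0.0043 M, 0.006 M, 0.0067 M and 0.0053 M, so the row rises, then falls, for a target “which builds as the isomers interconvert and is slowly drained to the over-reaction product”. It puts the same flask on top as the reckoning above, and it adds heights.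

**The flasks.** The simulation gives 0.00428 M, 0.00598 M, 0.00674 M and 0.00530 M, so the row rises, then falls, turning at a read 0.47 mM against the crest charge of 0.417 mM. Ochre at 1.25 d holds target 13.5% and over-reaction product 21.0%, as amber does at 2.50 d with 13.5% and 21.0%, while the catalyst stands at 100% of its charge in ochre. The crest charge puts ochre's crest at 1.04 d, and after 1.25 d the over-reaction step ran in ochre on the target still there, and by 2.50 d substrate stood at 18.5%, over-reaction product at 45.6% and target at 10.6%.

(The numbers of this flask were set for the occasion, and the outcome is calculated.)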